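Early on, the grey flask fills fast: by 0.208 d, X already stands at 12.5% of the G charged.

| setting | grey | ochre | flask |
|---|---|---|---|
| G | 0.50 M | 0.50 M | 0.50 M |
| Z | 1 M | 1 M | 1.00 M |
| Q | 0.75 M | 1.1 M | 0.750 M |
| remark | the very flask that is asked about, followed so far | run made earlier |  |
| time |  |  | 15 d |

| run | time / d | X / % | E / % |
|---|---|---|---|
| grey | 0.208 | 12.5 | 1.8 |
| grey | 0.333 | 12.0 | 3.1 |
| grey | 0.500 | 10.9 | 4.6 |
| grey | 0.833 | 8.8 | 7.3 |
| grey | 1.25 | 6.9 | 9.4 |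
| grey | 1.67 | 5.5 | 10.5 |
| grey | 2.50 | 3.3 | 12.1 |
| ochre | 2.00 | 4.3 | 23.9 |
| ochre | 4.00 | 0.9 | 27.1 |
| ochre | 6.00 | 0.1 | 27.9 |
| ochre | 8.00 | 0 | 27.8 |
| ochre | 10.0 | 0.2 | 27.2 |
| ochre | 12.0 | 0.1 | 28.0 |
| ochre | 15.0 | 0 | 27.4 |

(readings scatter by 0.3 percentage points)

* the best time, 15 d at the latest, for X
* the amount of X, in percent of the G charged, at that time
* the first time at which X reaches 6.2%, in the same percent



Two numbers of the grey run clash. Q is charged at 1.50 equivalents of G, yet X + E levels off near 16.0% of G. Let P be the amount of X + E at that level, φ the share of charged Q that reaches X, and Z̄ the mean of Z between start and end. The reckoning here supposes that Z competes with G for Q and takes Q one to one, and it replaces the falling Z curve by Z̄: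

P = 0.0800 M

φ = P / Q = 10.7%

Z̄ = Z − (Q − P)/2 = 0.665 M

κ = φ Z̄ = 0.0709 M

So 89.3% of the grey Q goes elsewhere. This capture number κ, the share of Q reaching X times the mean Z, is a selectivity factor with mean G folded in.

The ochre run tests the mean, though its own X + E enters Z̄. There Z̄ is 0.520 M, so κ gives X + E 30.0% of G, while ochre reads 28.0%.

The forecast gives 0.19 d (0.12 d to 0.27 d), 12.8% (12.3% to 13.8%) and 1.4 h (0.8 h to 2.3 h): “X therefore peaks early, before or around the first reading”.

The flask gives 0.243 d, 12.5% and 0.957 h.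

    G + Q → X (k = 3.40 × 10⁻⁵ M⁻¹ s⁻¹)
    Q + Z → L (k = 1.90 × 10⁻⁴ M⁻¹ s⁻¹)
    X + L → E (k = 2.30 × 10⁻⁵ M⁻¹ s⁻¹)
    G + L → D (k = 3.90 × 10⁻⁵ M⁻¹ s⁻¹)

At 0.0467 d, Q in the flask passes into L 8.2 times as fast as into X, so 10.8% of its use at that moment feeds X. In the neighbour flask with 1.7 M of Z, Z ends at 58% of its charge, so κ over a mean Z of 1.35 M gives E 7.90% of G, and that flask ends with E at 8.65%.

All runs were generated by integration for an exercise; the scatter is artificial.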